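## Analysis of the target

Target 34 is a 1,7,8,8a-tetrahydro-6H-isochromen-6-one. With isochromene numbering, ring A is the carbocycle C4a–C5–C6–C7–C8–C8a and ring B is the dihydropyran C1H2–O2–C3=C4–C4a–C8a. A linear vinylogous ester O2–C3=C4–C4a=C5–C6=O runs through both rings, C5 carries chlorine, and C3 carries the (9E,11E)-dienyl chain C9–C15.

Ring A holds three contiguous stereocentres: C7 (R, methyl and tertiary hydroxyl), C8 (R, secondary hydroxyl) and C8a (S, ring-fusion hydrogen). O7, O8 and the C1 branch lie on one face; the C7 methyl, H8 and H8a lie on the other. The chain carries C13 (R) and C14 (S) in an anti methyl/hydroxyl relation. These two centres are too far from the ring to be controlled by it, so both halves must be made enantiopure and joined.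

The sensitive points are three. H8a is the γ-hydrogen of the dienone and O8 sits β to that site, so base can expel O8 and flatten ring A into an ortho-quinol. The C7 α-ketol can cleave by retro-aldol at C7–C8. The enol ether and the polyene are sensitive to acid and to oxidants.

The difficulty is a fully substituted carbinol flanked by a second carbinol and a ring-fusion CH that must keep its configuration while two ring alkenes, the chlorine and the polyene are installed. The strategy rests on one feature: C6, C7 and C8 bear oxygen in a row and O8 is cis to C1 on the neighbouring C8a. This is what an endo [4+2] adduct of a C5=C6–C7=C8 diene oxygenated at C6, C7 and C8 with a C8a=C4a alkene activated by a C1 carbonyl would show.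

## Retrosynthetic reasoning

**Deprotection and chlorine.** 34 is traced to its acetonide/silyl ether 33, and the C5–Cl bond is cut to give 32. Chlorination is placed last because C5 is the α-carbon of the push–pull dienone and is the position that electrophiles should choose once the chromophore exists. No earlier intermediate then has to carry a vinyl chloride through base or palladium.

**Ring unsaturation.** The C3=C4 and C4a=C5 double bonds of 32 are removed one at a time, giving enone 30 and then saturated ketone 28. Both come from the C6 carbonyl by dehydrogenation. This is unambiguous because C7 is quaternary, so enolisation can only run towards C5 and from there, vinylogously, towards C4. The forward reactions must leave H8a alone.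

**Side chain.** The C9=C10 bond of 28 is cut to aldehyde 19 and allylic sulfone 27. Cutting here makes the route convergent and puts the two chain stereocentres into a small fragment made from the chiral pool (20, through the anti-methylated ester 21). The olefination is run on the saturated ketone, before the base-sensitive dienone exists.

**C7 methyl and C9 oxidation level.** 19 comes from 17 by unmasking and oxidising C9. The C7–CH3 bond of 17 is cut to give silyl enol ether 16. The enol ether fixes the enolate at C6/C7, and the cis-fused dioxolane dictates the face of alkylation.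

**C1 oxidation level.** The cyclic ether 16 is traced to lactone 13 through diol 14. The C1 carbonyl is needed only to activate the dienophile and is removed directly afterwards, while C6 is still masked as the enol ether, so hydride cannot touch C6.

**Key disconnection.** In 13 the bonds C8–C8a and C4a–C5 are cut, which opens ring A into lactone 6 and diene 12. No other cut delivers C8, C8a and C4a in one operation together with all three ring oxygens and a regiodefined enol ether for the methylation. The forward cycloaddition must be regioselective, endo, and anti to the C3 substituent of 6.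

**Fragments.** 6 is cut at its ring alkene (metathesis of acrylate 5) and at the ester, back to alcohol 3, epoxide 2 and 1. The C3 stereocentre bought with 1 serves only as the control element for C8a. 12 is the enol silyl ether of ketone 11, which comes through amide 10 and dioxole ester 9 from the commercial dioxolane ester 7.

## Alternatives that were turned down

**Alternative 1:** The C8–O8 bond and the C8a–H bond are cut, leading back to ortho-quinol A1, which already holds the whole carbon skeleton, the chlorine and the chain. In the forward step an arylboronic acid would esterify the C7 hydroxyl of A1, its B–OH oxygen would add to C8 (the δ-carbon of the C6 dienone) in a 5-exo fashion, and protonation at C8a would give the cyclic boronate A2. In its favour, the tether guarantees the cis 7,8-diol, the boronate shields one face so that H8a should arrive trans to O8, and the step count from a flat precursor is far lower than in the chosen route. Against it, A1 needs an enantioselective route to the C7 carbinol on a dienone prone to dimerise. The conjugate addition runs against a fully conjugated chromophore and can revert by the same elimination that threatens 34. Protonation can also occur at C5 instead of C8a. On step economy this alternative is clearly stronger. The chosen route offers in its place three ring stereocentres set by a concerted cycloaddition at an early, robust stage, with no reliance on an addition–elimination equilibrium at the most fragile point.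

**Alternative 2:** Both ring alkenes (C4a=C5 and C3=C4) are cut, giving the acyclic dienyne A3. A ruthenium alkylidene would load on the C5 vinyl group, close ring A onto the C4a≡C4 alkyne and pass the resulting C4 carbene to the C3 enol ether to close ring B, giving A4. In its favour, both rings and the ring diene appear in one step at the right oxidation pattern, so no dehydrogenations are needed; on this point it is better than the chosen route. Against it, A3 needs the C6–C7–C8–C8a array built centre by centre in an open chain. Its 2-alkoxytriene is fragile. The catalyst can initiate at the electron-rich enol ether (giving an inert Fischer-type carbene) or at the chain diene instead of the hindered C5 vinyl group. A4 still needs C6 oxidation and C5 chlorination. The chosen route sets the ring stereocentres from two four-step fragments and brings the polyene in only after all carbene-free ring chemistry is done.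

**Alternative 3:** The C4a–C8a and C7–C8 bonds are cut, giving A5, in which a 2-methyl-3-silyloxyfuran is tethered through C4–C3–O2–C1 to a (Z)-alkenylboronate. The intramolecular cycloaddition would close both rings to the oxanorbornene A6. Oxidation of the C–B bond would give O8, and opening of the oxygen bridge would release the C7 hydroxyl and the C4a=C5 enone. In its favour, the reaction is intramolecular, the C7 quaternary centre comes with the furan, the O8/C1 relation is fixed by alkene geometry, and one dehydrogenation is saved. On these points it is stronger. Against it, furan cycloadditions are reversible and an alkenylboronate is a weak dienophile, so the equilibrium may not favour A6. The silyloxyfuran is labile. Facial control has to pass from C3 through a flexible ether tether. A6 can revert during the oxidation. The chosen route forms a carbocycle irreversibly and keeps every intermediate before the key step simple and stable.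

Key step: step 9

Remark on the chemistry: 7 is written as its (R)-enantiomer; its only stereocentre is destroyed in step 5, so the other enantiomer or the racemate serves equally. Atom labels C1–C15 on intermediates are those of 34.

## Route

Step 1
Reactants: 1 (S)-glycidol
Product: 2 triisopropyl{[(2R)-oxiran-2-yl]methoxy}silane
Conditions: i-Pr3SiCl, imidazole, CH2Cl2, 0 °C → rt
Reagents that add atoms: chlorotriisopropylsilane, CC(C)[Si](Cl)(C(C)C)C(C)C
Why: Standard silylation of a primary alcohol; the epoxide stereocentre is untouched (the descriptor changes only because the silyl ether outranks the epoxide CH2). The TIPS group is chosen to outlast hydride, base and one equivalent of fluoride.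

Step 2
Reactants: 2 triisopropyl{[(2R)-oxiran-2-yl]methoxy}silane
Product: 3 (2R)-1-[(triisopropylsilyl)oxy]pent-4-en-2-ol
Conditions: CH2=CHMgBr, CuI (10 mol%), THF, −40 → −20 °C
Reagents that add atoms: vinylmagnesium bromide, C=C[Mg]Br
Why: Copper-catalysed Grignard opening of a terminal epoxide at its unsubstituted carbon; the carbinol centre (later C3) is not involved. The vinyl CH becomes C4a.

Step 3
Reactants: 3 (2R)-1-[(triisopropylsilyl)oxy]pent-4-en-2-ol; 4 acryloyl chloride
Product: 5 (2R)-1-[(triisopropylsilyl)oxy]pent-4-en-2-yl prop-2-enoate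
Conditions: Et3N, DMAP (cat.), CH2Cl2, 0 °C
Reagents that add atoms: none
Why: Acylation of a secondary alcohol; 4 supplies C1 and C8a.

Step 4
Reactants: 5 (2R)-1-[(triisopropylsilyl)oxy]pent-4-en-2-yl prop-2-enoate
Product: 6 (6R)-6-{[(triisopropylsilyl)oxy]methyl}-5,6-dihydro-2H-pyran-2-one
Conditions: second-generation Grubbs catalyst RuCl2(=CHPh)(H2IMes)(PCy3) (3 mol%), CH2Cl2 (0.01 M), 40 °C
Reagents that add atoms: none
Why: Ring-closing metathesis of an acrylate onto a terminal alkene, a routine entry to 6-substituted dihydropyranones, driven by loss of ethene.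

Step 5
Reactants: 7 methyl (4R)-2,2-dimethyl-1,3-dioxolane-4-carboxylate
Product: 9 methyl 2,2-dimethyl-1,3-dioxole-4-carboxylate, via 4-bromodioxolane ester 8 (not isolated)
Conditions: NBS, AIBN (cat.), PhCF3, 85 °C; then Et3N, 0 °C → rt
Reagents that add atoms: none
Why: Wohl–Ziegler-type radical bromination at the captodative C4–H (between ring oxygen and ester), then E2 loss of HBr across C4–C5. This is the halogenation/dehydrohalogenation that converts cyclic carbonates and tartrate acetonides into their dioxoles; the product is a stabilised push–pull alkene.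

Step 6
Reactants: 9 methyl 2,2-dimethyl-1,3-dioxole-4-carboxylate
Product: 10 N-methoxy-N,2,2-trimethyl-1,3-dioxole-4-carboxamide
Conditions: MeNHOMe·HCl, i-PrMgCl, THF, −20 °C
Reagents that add atoms: N,O-dimethylhydroxylamine hydrochloride, CNOC.Cl
Why: Weinreb amidation of an ester by the magnesium amide formed in the flask; attack is at the ester carbonyl.

Step 7
Reactants: 10 N-methoxy-N,2,2-trimethyl-1,3-dioxole-4-carboxamide
Product: 11 1-(2,2-dimethyl-1,3-dioxol-4-yl)ethan-1-one
Conditions: MeMgBr, THF, −78 → 0 °C
Reagents that add atoms: methylmagnesium bromide, C[Mg]Br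
Why: Weinreb ketone synthesis; the chelated tetrahedral adduct prevents over-addition. The new methyl is the future C5.

Step 8
Reactants: 11 1-(2,2-dimethyl-1,3-dioxol-4-yl)ethan-1-one
Product: 12 tert-butyl{[1-(2,2-dimethyl-1,3-dioxol-4-yl)ethenyl]oxy}dimethylsilane
Conditions: t-BuMe2SiOTf, Et3N, Et2O, 0 °C
Reagents that add atoms: tert-butyldimethylsilyl trifluoromethanesulfonate, CC(C)(C)[Si](C)(C)OS(=O)(=O)C(F)(F)F
Why: Soft enolisation of a β-alkoxy enone at its only enolisable position, the way 1-alkoxy-3-silyloxybutadienes are prepared. 12 is acid-sensitive and is used at once.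

Step 9
Reactants: 6 (6R)-6-{[(triisopropylsilyl)oxy]methyl}-5,6-dihydro-2H-pyran-2-one; 12 tert-butyl{[1-(2,2-dimethyl-1,3-dioxol-4-yl)ethenyl]oxy}dimethylsilane
Product: 13 (3R,4aR,8R,8aR)-6-[(tert-butyldimethylsilyl)oxy]-7,8-(isopropylidenedioxy)-3-{[(triisopropylsilyl)oxy]methyl}-3,4,4a,5,8,8a-hexahydro-1H-isochromen-1-one (cis-fused, C6=C7 silyl enol ether)
Conditions: 12 (2.5 equiv), BHT (cat.), PhMe, sealed tube, 130 °C
Reagents that add atoms: none
Why: Thermal, concerted but asynchronous normal-demand [4+2] cycloaddition: the HOMO of 12 is largest at the CH2 terminus C5, which bonds first to the β-carbon C4a of 6, and the oxygen-bearing terminus C8 then closes onto the α-carbon C8a. The closest known reaction type is the Diels–Alder addition of 1-alkoxy-3-silyloxybutadienes to 5,6-dihydro-2H-pyran-2-ones; here the dioxole only ties the 1- and 2-oxygens of such a diene together. Ring A closes as the six-membered cycloadduct ring through two sigma bonds (C4a–C5 and C8–C8a) formed suprafacially on both partners, so ring B ends cis-fused at C4a and C8a. C8 is set by the endo transition state: the dioxole holds O8 in the outside position of the s-cis diene, and with the lactone carbonyl under the diene O8 ends cis to C1. The absolute sense at C4a, C8a and C8 is set by the C3 stereocentre of 6, since the diene should approach the half-chair lactone on the face opposite the CH2OTIPS group, as conjugate additions to 6-substituted dihydropyranones do. The step needs regio-, endo- and facial selectivity: the first rests on the reinforcing 1-oxy and 3-silyloxy donors outweighing the single opposing 2-oxy donor, the second on the cis-locked cyclic dienophile, the third on the C3 substituent. Facial isomers remain separable because C3 is still stereogenic in 13, and the adduct keeps a regiodefined C6=C7 silyl enol ether for the next C–C bond.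

Step 10
Reactants: 13 the cis-fused lactone adduct
Product: 14 C1,C3-diol from 13 (CH2OH on C8a, free C3–OH; C6=C7 silyl enol ether, 7,8-acetonide and TIPS ether kept; stereocentres as in 13)
Conditions: LiAlH4, THF, 0 °C
Reagents that add atoms: none
Why: Hydride reduction of the lactone to the diol once the carbonyl has done its work as activator; silyl enol ether, acetonide and TIPS ether are inert to hydride and to the basic work-up. C6 is still masked, so no ketone is reduced.

Step 11
Reactants: 14 the C1,C3-diol
Product: 16 (3R,4aR,8R,8aS)-6-[(tert-butyldimethylsilyl)oxy]-7,8-(isopropylidenedioxy)-3-{[(triisopropylsilyl)oxy]methyl}-3,4,4a,5,8,8a-hexahydro-1H-isochromene, via C1 tosylate 15 (not isolated)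
Conditions: NaH, 1-(p-toluenesulfonyl)imidazole, THF, 0 °C → rt
Reagents that add atoms: none
Why: One-pot Williamson cycloetherification: the primary C1 alkoxide is sulfonylated first and the C3 alkoxide closes ring B by 6-exo-tet displacement, with retention at C3. The non-acidic conditions spare the silyl enol ether, and the C3 configuration is in any case needed no longer.

Step 12
Reactants: 16 the cyclic ether silyl enol ether
Product: 17 (3R,4aR,7R,8R,8aS)-7,8-(isopropylidenedioxy)-7-methyl-3-{[(triisopropylsilyl)oxy]methyl}octahydro-6H-isochromen-6-one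
Conditions: (Me2N)3S+ Me3SiF2− (TASF, 1.1 equiv), MeI (excess), THF, −78 → −20 °C
Reagents that add atoms: iodomethane, CI
Why: Fluoride-mediated regiospecific alkylation of a silyl enol ether: fluoride cleaves the enol Si–O bond and the C6/C7 enolate is C-methylated at C7 before it can equilibrate. The methyl should enter on the face opposite O8 and C1, the only approach that leaves the dioxolane cis-fused, which sets C7 (R). C7 is then quaternary, so the C6 ketone can enolise only towards C5.

Step 13
Reactants: 17 the C7-methyl ketone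
Product: 18 (3R,4aR,7R,8R,8aS)-3-(hydroxymethyl)-7,8-(isopropylidenedioxy)-7-methyloctahydro-6H-isochromen-6-one
Conditions: Bu4NF, THF, 0 °C → rt
Reagents that add atoms: none
Why: Fluoride cleavage of the primary TIPS ether. The ketone tolerates the basic fluoride because its only enolate (towards C5) has no β-leaving group.

Step 14
Reactants: 18 the C9 alcohol
Product: 19 (3R,4aR,7R,8R,8aS)-7,8-(isopropylidenedioxy)-7-methyl-6-oxooctahydro-1H-isochromene-3-carbaldehyde
Conditions: Dess–Martin periodinane, CH2Cl2, 0 °C → rt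
Reagents that add atoms: none
Why: Neutral oxidation of a primary alcohol to the α-alkoxy aldehyde, used crude. Any epimerisation at C3 is without consequence because C3 becomes sp2 in step 24.

Step 15
Reactants: 20 ethyl (3S)-3-hydroxybutanoate
Product: 21 ethyl (2S,3S)-3-hydroxy-2-methylbutanoate
Conditions: LiN(i-Pr)2 (2.2 equiv), THF, −78 → −20 °C; MeI, DMPU, −78 → 0 °C
Reagents that add atoms: iodomethane, CI
Why: Fráter–Seebach alkylation: the chelated alkoxide–enolate dianion is methylated anti to the C3 substituent, which sets C13 relative to the pool-derived C14.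

Step 16
Reactants: 21 ethyl (2S,3S)-3-hydroxy-2-methylbutanoate
Product: 22 ethyl (2S,3S)-3-[(tert-butyldimethylsilyl)oxy]-2-methylbutanoate
Conditions: t-BuMe2SiCl, imidazole, DMF, rt
Reagents that add atoms: tert-butylchlorodimethylsilane, CC(C)(C)[Si](C)(C)Cl
Why: Standard silylation of a secondary alcohol; the TBS ether lasts until the final acid step.

Step 17
Reactants: 22 ethyl (2S,3S)-3-[(tert-butyldimethylsilyl)oxy]-2-methylbutanoate
Product: 23 (2S,3S)-3-[(tert-butyldimethylsilyl)oxy]-2-methylbutanal
Conditions: i-Bu2AlH (1.1 equiv), CH2Cl2, −78 °C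
Reagents that add atoms: none
Why: Partial reduction of an ester to the aldehyde through the aluminium hemiacetal that is stable at low temperature. The α-stereocentre is kept by using the aldehyde cold and crude.

Step 18
Reactants: 23 (2S,3S)-3-[(tert-butyldimethylsilyl)oxy]-2-methylbutanal
Product: 24 ethyl (2E,4R,5S)-5-[(tert-butyldimethylsilyl)oxy]-2,4-dimethylhex-2-enoate
Conditions: Ph3P=C(CH3)CO2Et, PhMe, 80 °C
Reagents that add atoms: ethyl 2-(triphenylphosphoranylidene)propanoate, CCOC(=O)C(C)=P(c1ccccc1)(c1ccccc1)c1ccccc1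
Why: Wittig reaction of a stabilised, α-branched ylide, which should give the (E)-trisubstituted enoate (the C11=C12 alkene) under neutral conditions without epimerising C13.

Step 19
Reactants: 24 ethyl (2E,4R,5S)-5-[(tert-butyldimethylsilyl)oxy]-2,4-dimethylhex-2-enoate
Product: 25 (2E,4R,5S)-5-[(tert-butyldimethylsilyl)oxy]-2,4-dimethylhex-2-en-1-ol
Conditions: i-Bu2AlH (2.2 equiv), CH2Cl2, −78 °C
Reagents that add atoms: none
Why: 1,2-Reduction of an enoate to the allylic alcohol.

Step 20
Reactants: 25 (2E,4R,5S)-5-[(tert-butyldimethylsilyl)oxy]-2,4-dimethylhex-2-en-1-ol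
Product: 26 5-{[(2E,4R,5S)-5-[(tert-butyldimethylsilyl)oxy]-2,4-dimethylhex-2-en-1-yl]sulfanyl}-1-phenyl-1H-tetrazole
Conditions: 1-phenyl-1H-tetrazole-5-thiol, PPh3, DIAD, THF, 0 °C → rt
Reagents that add atoms: 1-phenyl-1H-tetrazole-5-thiol, Sc1nnnn1-c1ccccc1
Why: Mitsunobu thioetherification of a primary allylic alcohol by direct displacement at C10.

Step 21
Reactants: 26 the allylic tetrazolyl sulfide
Product: 27 5-{[(2E,4R,5S)-5-[(tert-butyldimethylsilyl)oxy]-2,4-dimethylhex-2-en-1-yl]sulfonyl}-1-phenyl-1H-tetrazole
Conditions: (NH4)6Mo7O24·4H2O (cat.), H2O2 (30% aq.), EtOH, 0 °C → rt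
Reagents that add atoms: hydrogen peroxide, OO
Why: Molybdate-catalysed oxidation of sulfide to sulfone, which is selective for sulfur over a trisubstituted alkene.

Step 22
Reactants: 19 the C9 aldehyde; 27 the allylic tetrazolyl sulfone
Product: 28 (3R,4aR,7R,8R,8aS)-3-[(1E,3E,5R,6S)-6-[(tert-butyldimethylsilyl)oxy]-3,5-dimethylhepta-1,3-dien-1-yl]-7,8-(isopropylidenedioxy)-7-methyloctahydro-6H-isochromen-6-one
Conditions: KN(SiMe3)2, 18-crown-6, THF, −78 °C → rt (base added last to the mixture of 19 and 27)
Reagents that add atoms: none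
Why: Julia–Kocienski olefination: the sulfone anion adds to the aldehyde, and Smiles rearrangement with loss of SO2 and the tetrazolate forms C9=C10. A sequestered potassium counter-ion should favour the E alkene. The sulfone is the most acidic component, so the hindered C6 ketone should be neither enolised nor attacked, and the olefination precedes the base-sensitive dienone.

Step 23
Reactants: 28 the saturated ketone with the side chain
Product: 30 (3R,7R,8R,8aS)-3-[(1E,3E,5R,6S)-6-[(tert-butyldimethylsilyl)oxy]-3,5-dimethylhepta-1,3-dien-1-yl]-7,8-(isopropylidenedioxy)-7-methyl-1,3,4,7,8,8a-hexahydro-6H-isochromen-6-one, via C5=C6 trimethylsilyl enol ether 29 (not isolated)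
Conditions: LiN(SiMe3)2, Me3SiCl, THF, −78 °C; then Pd(OAc)2, MeCN, rt
Reagents that add atoms: none
Why: Saegusa–Ito dehydrogenation: the ketone can enolise only towards C5, and palladation at C5 followed by β-hydride loss of H4a gives the C4a=C5 enone. C8a is not touched.

Step 24
Reactants: 30 the C4a=C5 enone
Product: 32 (7R,8R,8aS)-3-[(1E,3E,5R,6S)-6-[(tert-butyldimethylsilyl)oxy]-3,5-dimethylhepta-1,3-dien-1-yl]-7,8-(isopropylidenedioxy)-7-methyl-1,7,8,8a-tetrahydro-6H-isochromen-6-one, via C6 trimethylsilyl dienol ether 31 (not isolated)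
Conditions: Me3SiOTf, Et3N, CH2Cl2, 0 °C; then Pd(OAc)2, MeCN, rt
Reagents that add atoms: none
Why: Vinylogous Saegusa–Ito oxidation: soft enolisation removes a γ-hydrogen from C4 to give the heteroannular dienol ether (C5=C6, C4a=C4), the direction that enones fused at the β-carbon normally take. Palladation at C4 and β-hydride loss of the oxygen-activated H3 then give the linear dienone. C3 becomes sp2 here, so its configuration is no longer relevant.

Step 25
Reactants: 32 the des-chloro dienone
Product: 33 (7R,8R,8aS)-3-[(1E,3E,5R,6S)-6-[(tert-butyldimethylsilyl)oxy]-3,5-dimethylhepta-1,3-dien-1-yl]-5-chloro-7,8-(isopropylidenedioxy)-7-methyl-1,7,8,8a-tetrahydro-6H-isochromen-6-one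
Conditions: NCS (1.05 equiv), MeCN, 0 °C → rt, dark
Reagents that add atoms: N-chlorosuccinimide, O=C1CCC(=O)N1Cl
Why: Electrophilic chlorination of a vinylogous ester at its α-carbon C5, as in C5 halogenation of isochromen-6-one (azaphilone-type) dienones. Attack at C5 gives a cation stabilised by O2 through C4a–C4=C3, and loss of H5 restores the chromophore.

Step 26
Reactants: 33 the protected chloride
Product: 34 (7R,8R,8aS)-5-chloro-7,8-dihydroxy-3-[(1E,3E,5R,6S)-6-hydroxy-3,5-dimethylhepta-1,3-dien-1-yl]-7-methyl-1,7,8,8a-tetrahydro-6H-isochromen-6-one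
Conditions: CF3CO2H/H2O (9:1), 0 °C; NaHCO3 work-up
Reagents that add atoms: none
Why: Acid hydrolysis removes the acetonide and the secondary TBS ether in one operation. Acid is used because base would trigger loss of O8 through the γ-position C8a; the vinylogous ester is deactivated towards protonation, so cold, brief exposure should be tolerated.

## Compound list

1 | (S)-glycidol | OC[C@H]1CO1 | starting material
2 | triisopropyl{[(2R)-oxiran-2-yl]methoxy}silane | CC(C)[Si](C(C)C)(C(C)C)OC[C@H]1CO1 | intermediate
3 | (2R)-1-[(triisopropylsilyl)oxy]pent-4-en-2-ol | CC(C)[Si](C(C)C)(C(C)C)OC[C@H](O)CC=C | intermediate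
4 | acryloyl chloride | C=CC(=O)Cl | starting material
5 | (2R)-1-[(triisopropylsilyl)oxy]pent-4-en-2-yl prop-2-enoate | C=CC(=O)O[C@H](CC=C)CO[Si](C(C)C)(C(C)C)C(C)C | intermediate
6 | (6R)-6-{[(triisopropylsilyl)oxy]methyl}-5,6-dihydro-2H-pyran-2-one | O=C1C=CC[C@H](CO[Si](C(C)C)(C(C)C)C(C)C)O1 | intermediate
7 | methyl (4R)-2,2-dimethyl-1,3-dioxolane-4-carboxylate | COC(=O)[C@H]1COC(C)(C)O1 | starting material
8 | methyl 4-bromo-2,2-dimethyl-1,3-dioxolane-4-carboxylate (racemic) | COC(=O)C1(Br)COC(C)(C)O1 | intermediate
9 | methyl 2,2-dimethyl-1,3-dioxole-4-carboxylate | COC(=O)C1=COC(C)(C)O1 | intermediate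
10 | N-methoxy-N,2,2-trimethyl-1,3-dioxole-4-carboxamide | CON(C)C(=O)C1=COC(C)(C)O1 | intermediate
11 | 1-(2,2-dimethyl-1,3-dioxol-4-yl)ethan-1-one | CC(=O)C1=COC(C)(C)O1 | intermediate
12 | tert-butyl{[1-(2,2-dimethyl-1,3-dioxol-4-yl)ethenyl]oxy}dimethylsilane | C=C(O[Si](C)(C)C(C)(C)C)C1=COC(C)(C)O1 | intermediate
13 | (3R,4aR,8R,8aR)-6-[(tert-butyldimethylsilyl)oxy]-7,8-(isopropylidenedioxy)-3-{[(triisopropylsilyl)oxy]methyl}-3,4,4a,5,8,8a-hexahydro-1H-isochromen-1-one | O=C1O[C@@H](CO[Si](C(C)C)(C(C)C)C(C)C)C[C@@H]2CC(O[Si](C)(C)C(C)(C)C)=C3OC(C)(C)O[C@@H]3[C@H]12 | intermediate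
14 | C1,C3-diol from 13 (CH2OH on C8a, C3–OH; stereocentres as in 13) | OC[C@H]1[C@H]2OC(C)(C)OC2=C(O[Si](C)(C)C(C)(C)C)C[C@H]1C[C@@H](O)CO[Si](C(C)C)(C(C)C)C(C)C | intermediate
15 | C1 p-toluenesulfonate of 14 | Cc1ccc(cc1)S(=O)(=O)OC[C@H]1[C@H]2OC(C)(C)OC2=C(O[Si](C)(C)C(C)(C)C)C[C@H]1C[C@@H](O)CO[Si](C(C)C)(C(C)C)C(C)C | intermediate
16 | (3R,4aR,8R,8aS)-6-[(tert-butyldimethylsilyl)oxy]-7,8-(isopropylidenedioxy)-3-{[(triisopropylsilyl)oxy]methyl}-3,4,4a,5,8,8a-hexahydro-1H-isochromene | C1O[C@@H](CO[Si](C(C)C)(C(C)C)C(C)C)C[C@@H]2CC(O[Si](C)(C)C(C)(C)C)=C3OC(C)(C)O[C@@H]3[C@H]12 | intermediate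
17 | (3R,4aR,7R,8R,8aS)-7,8-(isopropylidenedioxy)-7-methyl-3-{[(triisopropylsilyl)oxy]methyl}octahydro-6H-isochromen-6-one | CC(C)[Si](C(C)C)(C(C)C)OC[C@H]1C[C@@H]2CC(=O)[C@]3(C)OC(C)(C)O[C@@H]3[C@@H]2CO1 | intermediate
18 | (3R,4aR,7R,8R,8aS)-3-(hydroxymethyl)-7,8-(isopropylidenedioxy)-7-methyloctahydro-6H-isochromen-6-one | OC[C@H]1C[C@@H]2CC(=O)[C@]3(C)OC(C)(C)O[C@@H]3[C@@H]2CO1 | intermediate
19 | (3R,4aR,7R,8R,8aS)-7,8-(isopropylidenedioxy)-7-methyl-6-oxooctahydro-1H-isochromene-3-carbaldehyde | O=C[C@H]1C[C@@H]2CC(=O)[C@]3(C)OC(C)(C)O[C@@H]3[C@@H]2CO1 | intermediate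
20 | ethyl (3S)-3-hydroxybutanoate | CCOC(=O)C[C@H](C)O | starting material
21 | ethyl (2S,3S)-3-hydroxy-2-methylbutanoate | CCOC(=O)[C@@H](C)[C@H](C)O | intermediate
22 | ethyl (2S,3S)-3-[(tert-butyldimethylsilyl)oxy]-2-methylbutanoate | CCOC(=O)[C@@H](C)[C@H](C)O[Si](C)(C)C(C)(C)C | intermediate
23 | (2S,3S)-3-[(tert-butyldimethylsilyl)oxy]-2-methylbutanal | O=C[C@@H](C)[C@H](C)O[Si](C)(C)C(C)(C)C | intermediate
24 | ethyl (2E,4R,5S)-5-[(tert-butyldimethylsilyl)oxy]-2,4-dimethylhex-2-enoate | CCOC(=O)/C(C)=C/[C@@H](C)[C@H](C)O[Si](C)(C)C(C)(C)C | intermediate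
25 | (2E,4R,5S)-5-[(tert-butyldimethylsilyl)oxy]-2,4-dimethylhex-2-en-1-ol | OC/C(C)=C/[C@@H](C)[C@H](C)O[Si](C)(C)C(C)(C)C | intermediate
26 | 5-{[(2E,4R,5S)-5-[(tert-butyldimethylsilyl)oxy]-2,4-dimethylhex-2-en-1-yl]sulfanyl}-1-phenyl-1H-tetrazole | c1ccccc1-n1nnnc1SC/C(C)=C/[C@@H](C)[C@H](C)O[Si](C)(C)C(C)(C)C | intermediate
27 | 5-{[(2E,4R,5S)-5-[(tert-butyldimethylsilyl)oxy]-2,4-dimethylhex-2-en-1-yl]sulfonyl}-1-phenyl-1H-tetrazole | c1ccccc1-n1nnnc1S(=O)(=O)C/C(C)=C/[C@@H](C)[C@H](C)O[Si](C)(C)C(C)(C)C | intermediate
28 | (3R,4aR,7R,8R,8aS)-3-[(1E,3E,5R,6S)-6-[(tert-butyldimethylsilyl)oxy]-3,5-dimethylhepta-1,3-dien-1-yl]-7,8-(isopropylidenedioxy)-7-methyloctahydro-6H-isochromen-6-one | CC(/C=C/[C@H]1C[C@@H]2CC(=O)[C@]3(C)OC(C)(C)O[C@@H]3[C@@H]2CO1)=C\[C@@H](C)[C@H](C)O[Si](C)(C)C(C)(C)C | intermediate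
29 | C5=C6 trimethylsilyl enol ether of 28 | CC(/C=C/[C@H]1C[C@@H]2C=C(O[Si](C)(C)C)[C@]3(C)OC(C)(C)O[C@@H]3[C@@H]2CO1)=C\[C@@H](C)[C@H](C)O[Si](C)(C)C(C)(C)C | intermediate
30 | (3R,7R,8R,8aS)-3-[(1E,3E,5R,6S)-6-[(tert-butyldimethylsilyl)oxy]-3,5-dimethylhepta-1,3-dien-1-yl]-7,8-(isopropylidenedioxy)-7-methyl-1,3,4,7,8,8a-hexahydro-6H-isochromen-6-one | CC(/C=C/[C@H]1CC2=CC(=O)[C@]3(C)OC(C)(C)O[C@@H]3[C@@H]2CO1)=C\[C@@H](C)[C@H](C)O[Si](C)(C)C(C)(C)C | intermediate
31 | C6 trimethylsilyl dienol ether of 30 (C5=C6, C4a=C4) | CC(/C=C/[C@H]1C=C2C=C(O[Si](C)(C)C)[C@]3(C)OC(C)(C)O[C@@H]3[C@@H]2CO1)=C\[C@@H](C)[C@H](C)O[Si](C)(C)C(C)(C)C | intermediate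
32 | (7R,8R,8aS)-3-[(1E,3E,5R,6S)-6-[(tert-butyldimethylsilyl)oxy]-3,5-dimethylhepta-1,3-dien-1-yl]-7,8-(isopropylidenedioxy)-7-methyl-1,7,8,8a-tetrahydro-6H-isochromen-6-one | CC(/C=C/C1=CC2=CC(=O)[C@]3(C)OC(C)(C)O[C@@H]3[C@@H]2CO1)=C\[C@@H](C)[C@H](C)O[Si](C)(C)C(C)(C)C | intermediate
33 | (7R,8R,8aS)-3-[(1E,3E,5R,6S)-6-[(tert-butyldimethylsilyl)oxy]-3,5-dimethylhepta-1,3-dien-1-yl]-5-chloro-7,8-(isopropylidenedioxy)-7-methyl-1,7,8,8a-tetrahydro-6H-isochromen-6-one | CC(/C=C/C1=CC2=C(Cl)C(=O)[C@]3(C)OC(C)(C)O[C@@H]3[C@@H]2CO1)=C\[C@@H](C)[C@H](C)O[Si](C)(C)C(C)(C)C | intermediate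
34 | (7R,8R,8aS)-5-chloro-7,8-dihydroxy-3-[(1E,3E,5R,6S)-6-hydroxy-3,5-dimethylhepta-1,3-dien-1-yl]-7-methyl-1,7,8,8a-tetrahydro-6H-isochromen-6-one | CC(/C=C/C1=CC2=C(Cl)C(=O)[C@](C)(O)[C@H](O)[C@@H]2CO1)=C\[C@@H](C)[C@H](C)O | target

## Step count and least certain steps

Total step count: 26. Longest linear sequence: 15 steps (steps 1–4, 9–14 and 22–26).

**Step 9 (key step).** The unactivated δ-lactone is a weak dienophile, so the cycloaddition may be slower than thermal decay of the electron-rich diene. The extra 2-oxy donor may also erode the regiochemistry, and facial control by the remote C3 substituent may be incomplete. Fallback, from 6 back to 13: bromine addition to 6 gives the trans-3,4-dibromolactone F1, and triethylamine removes HBr to give the 3-bromolactone F2, a markedly better dienophile of the α-haloenone type. Cycloaddition of F2 with 12 at lower temperature, again endo with respect to the carbonyl, should give the 8a-bromo adduct F3. Radical debromination (Bu3SnH, AIBN) should place hydrogen on the convex face of the C8a radical and return the cis-fused lactone 13.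

**Step 12.** The enolate carbon is fully substituted and oxygen-bearing, so O-methylation or proton transfer (giving the unmethylated ketone) may compete with C-methylation, and fluoride may start to cleave the TIPS ether. Fallback, from 16 back to 17: Simmons–Smith cyclopropanation of the enol ether double bond (Et2Zn, CH2I2) gives the silyloxycyclopropane F4. The carbenoid is held to the face opposite O8 by the same cis-fusion argument. Fluoride then opens the cyclopropanolate at the C6–CH2 bond, the methylene becomes the C7 methyl, and 17 results without any free enolate alkylation.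

**Step 22.** Allylic sulfone anions can give only moderate E selectivity at C9=C10, and the basic anion can enolise the α-alkoxy aldehyde. Fallback, from 19 (with 23 for the chain) back to 28: Takai olefination of 19 (CrCl2, CHI3) gives the (E)-vinyl iodide F5. Aldehyde 23 is converted by the Ohira–Bestmann reagent to the terminal alkyne F6 and by n-BuLi/MeI to the methylalkyne F7; palladium-catalysed syn-hydrostannation (Bu3SnH, PdCl2(PPh3)2) places tin on the less hindered carbon to give the (E)-alkenylstannane F8. Stille coupling of F5 with F8 (Pd2(dba)3, AsPh3) forms the C10–C11 bond with both alkene geometries already fixed and gives 28.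

**Step 24.** Dienolisation may run towards C8a instead of C4, which would destroy the C8a stereocentre or expel O8, and the palladium salt may also engage the side-chain diene. Fallback, from 19 back to 32: the C3=C4 bond is made first from the aldehyde side, where no γ-position is involved. Me3SiOTf/Et3N at −78 °C silylates the aldehyde in preference to the hindered ketone, giving the enol ether F9, and Pd(OAc)2 converts it to the 2-alkoxy enal F10. Julia–Kocienski coupling of F10 with 27 gives the trienyl enol ether F11. Its ketone is then dehydrogenated as in step 23, through the C5=C6 silyl enol ether F12, to give 32.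

**Step 25.** Chlorination may occur at C4 or on the side-chain polyene instead of C5, or go twice. Fallback, from 28 back to 33: chlorine is put on sp3 C5 by enolate chemistry, where the site is not in doubt. LiN(SiMe3)2 then NCS gives the 5-chloroketone F13, and a second round gives the 5,5-dichloroketone F14. Dehydrochlorination (LiCl, Li2CO3, DMF, 100 °C) removes H4a and one chlorine to give the 5-chloroenone F15. The step 24 protocol, through dienol ether F16, then gives 33.

## Further compounds

F1 | step 9 | (6R)-3,4-dibromo-6-{[(triisopropylsilyl)oxy]methyl}tetrahydro-2H-pyran-2-one (3,4-trans, both facial isomers) | O=C1C(Br)C(Br)C[C@H](CO[Si](C(C)C)(C(C)C)C(C)C)O1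
F2 | step 9 | (6R)-3-bromo-6-{[(triisopropylsilyl)oxy]methyl}-5,6-dihydro-2H-pyran-2-one | O=C1C(Br)=CC[C@H](CO[Si](C(C)C)(C(C)C)C(C)C)O1
F3 | step 9 | 8a-bromo analogue of 13 (Br in place of H8a, cis-fused) | O=C1O[C@@H](CO[Si](C(C)C)(C(C)C)C(C)C)C[C@@H]2CC(O[Si](C)(C)C(C)(C)C)=C3OC(C)(C)O[C@@H]3[C@]12Br
F4 | step 12 | 6,7-methano derivative of 16 (silyloxycyclopropane, CH2 on the face opposite O8) | C1O[C@@H](CO[Si](C(C)C)(C(C)C)C(C)C)C[C@@H]2C[C@@]4(O[Si](C)(C)C(C)(C)C)C[C@@]34OC(C)(C)O[C@@H]3[C@H]12
F5 | step 22 | (E)-2-iodoethenyl analogue of 19 (C3–CH=CH–I) | I/C=C/[C@H]1C[C@@H]2CC(=O)[C@]3(C)OC(C)(C)O[C@@H]3[C@@H]2CO1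
F6 | step 22 | tert-butyldimethyl{[(2S,3R)-3-methylpent-4-yn-2-yl]oxy}silane | C#C[C@@H](C)[C@H](C)O[Si](C)(C)C(C)(C)C
F7 | step 22 | tert-butyldimethyl{[(2S,3R)-3-methylhex-4-yn-2-yl]oxy}silane | CC#C[C@@H](C)[C@H](C)O[Si](C)(C)C(C)(C)C
F8 | step 22 | tributyl[(2E,4R,5S)-5-[(tert-butyldimethylsilyl)oxy]-4-methylhex-2-en-2-yl]stannane | C/C(=C\[C@@H](C)[C@H](C)O[Si](C)(C)C(C)(C)C)[Sn](CCCC)(CCCC)CCCC
F9 | step 24 | trimethylsilyl enol ether of aldehyde 19 (C9=C3, E/Z mixture) | C[Si](C)(C)OC=C1C[C@@H]2CC(=O)[C@]3(C)OC(C)(C)O[C@@H]3[C@@H]2CO1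
F10 | step 24 | (4aR,7R,8R,8aS)-7,8-(isopropylidenedioxy)-7-methyl-6-oxo-4a,5,6,7,8,8a-hexahydro-1H-isochromene-3-carbaldehyde | O=CC1=C[C@@H]2CC(=O)[C@]3(C)OC(C)(C)O[C@@H]3[C@@H]2CO1
F11 | step 24 | 3,4-didehydro analogue of 28 (C3=C4 enol ether, C6 ketone, C4a–H) | CC(/C=C/C1=C[C@@H]2CC(=O)[C@]3(C)OC(C)(C)O[C@@H]3[C@@H]2CO1)=C\[C@@H](C)[C@H](C)O[Si](C)(C)C(C)(C)C
F12 | step 24 | C5=C6 trimethylsilyl enol ether of F11 | CC(/C=C/C1=C[C@@H]2C=C(O[Si](C)(C)C)[C@]3(C)OC(C)(C)O[C@@H]3[C@@H]2CO1)=C\[C@@H](C)[C@H](C)O[Si](C)(C)C(C)(C)C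
F13 | step 25 | 5-chloro derivative of 28 (C5 epimers) | CC(/C=C/[C@H]1C[C@@H]2C(Cl)C(=O)[C@]3(C)OC(C)(C)O[C@@H]3[C@@H]2CO1)=C\[C@@H](C)[C@H](C)O[Si](C)(C)C(C)(C)C
F14 | step 25 | 5,5-dichloro derivative of 28 | CC(/C=C/[C@H]1C[C@@H]2C(Cl)(Cl)C(=O)[C@]3(C)OC(C)(C)O[C@@H]3[C@@H]2CO1)=C\[C@@H](C)[C@H](C)O[Si](C)(C)C(C)(C)C
F15 | step 25 | 5-chloro derivative of 30 | CC(/C=C/[C@H]1CC2=C(Cl)C(=O)[C@]3(C)OC(C)(C)O[C@@H]3[C@@H]2CO1)=C\[C@@H](C)[C@H](C)O[Si](C)(C)C(C)(C)C
F16 | step 25 | 5-chloro derivative of 31 | CC(/C=C/[C@H]1C=C2C(Cl)=C(O[Si](C)(C)C)[C@]3(C)OC(C)(C)O[C@@H]3[C@@H]2CO1)=C\[C@@H](C)[C@H](C)O[Si](C)(C)C(C)(C)C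
A1 | alternative 1 | ortho-quinol: (7R)-5-chloro-7-hydroxy-3-[(1E,3E,5R,6S)-6-hydroxy-3,5-dimethylhepta-1,3-dien-1-yl]-7-methyl-1,7-dihydro-6H-isochromen-6-one | CC(/C=C/C1=CC2=C(Cl)C(=O)[C@](C)(O)C=C2CO1)=C\[C@@H](C)[C@H](C)O
A2 | alternative 1 | cyclic phenylboronate of the 7,8-diol of 34 | C1(/C=C/C(C)=C/[C@@H](C)[C@H](C)O)=CC2=C(Cl)C(=O)[C@]3(C)OB(c4ccccc4)O[C@@H]3[C@@H]2CO1
A3 | alternative 2 | acyclic dienyne with C5 vinyl group, C4a≡C4 alkyne, C3 enol ether, C6 triethylsilyl ether and 7,8-acetonide | C=C[C@H](O[Si](CC)(CC)CC)[C@]1(C)OC(C)(C)O[C@@H]1[C@@H](C#C)COC(=C)/C=C/C(C)=C/[C@@H](C)[C@H](C)O[Si](C)(C)C(C)(C)C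
A4 | alternative 2 | bicyclic dienol ether with C6 triethylsilyl ether and 7,8-acetonide, no chlorine | C1(/C=C/C(C)=C/[C@@H](C)[C@H](C)O[Si](C)(C)C(C)(C)C)=CC2=C[C@H](O[Si](CC)(CC)CC)[C@]3(C)OC(C)(C)O[C@@H]3[C@@H]2CO1
A5 | alternative 3 | 2-methyl-3-silyloxyfuran tethered through C4–C3–O2–C1 to a (Z)-alkenyl pinacolboronate | CC(C)[Si](C(C)C)(C(C)C)OC[C@@H](Cc1cc(O[Si](C)(C)C(C)(C)C)c(C)o1)OC/C=C\B1OC(C)(C)C(C)(C)O1
A6 | alternative 3 | exo oxanorbornene adduct (C6 silyl enol ether, boron on C8, oxygen bridge C7 to C4a) | CC(C)[Si](C(C)C)(C(C)C)OC[C@H]1C[C@]23C=C(O[Si](C)(C)C(C)(C)C)[C@](C)(O2)[C@H](B4OC(C)(C)C(C)(C)O4)[C@@H]3CO1
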